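**Retrosynthetic overview**
- The target (2-methoxy-6-octadecyl-1,4-benzoquinone) comes from its hydroquinone (Ag2O), which comes from a dienylketene by a 6π electrocyclisation that forms the bond between the quinone carbonyl carbon C1 and the methoxy-bearing C2. The ketene forms in the same flask by 4π opening of 4-hydroxy-4-[(Z)-2-methoxyvinyl]-2-octadecylcyclobutenone.
- Enabling feature: in the six-membered ring, C1 is a carbonyl flanked by C6 (octadecyl) and C2 (OMe), and the second oxygen sits para on C4 between the CH carbons C3 and C5. C1 can therefore be a ketene carbon, C2=C3 the enol-ether end of a triene, and C4–O the carbinol of a strained four-membered ring (C4, C5, C6, C1) whose strain drives the cascade.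
- The cyclobutenone is built regiodefined from diisopropyl squarate: semisquarate, reduction of its ketone (parks the future C1 as a carbinol), Stork–Danheiser introduction of the chain with octadecylmagnesium chloride, methoxyacetylide addition, cis-semihydrogenation, MnO2.
- Ring order: the four-membered ring is bought with the squarate; the six-membered quinone ring is the only ring formed and is closed last.

Key step: step 7

Remark: the target has no stereocentre, so racemates and diastereomer mixtures of the intermediates are carried through as such.

**Step 1**
Reactants: 1 diisopropyl squarate (3,4-diisopropoxycyclobut-3-ene-1,2-dione)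
Product: 3 3-isopropoxycyclobut-3-ene-1,2-dione, via 4-hydroxy-2,3-diisopropoxycyclobut-2-en-1-one 2 (not isolated)
Conditions: LiAlH(OtBu)3 (1.0 equiv), THF, −78 °C; then 6 M HCl, CH2Cl2, 0 °C to rt
Reagents that add atoms: water, O
Why: The bulky hydride should reduce one vinylogous ester carbonyl 1,2 to give racemic carbinol 2, and acid should then ionise this carbinol to an isopropoxy-stabilised cyclobutenyl cation whose hydrolysis releases isopropanol (vinylogous ester hydrolysis with allylic transposition, the standard squarate-to-semisquarate conversion), which removes the stereocentre again.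

**Step 2**
Reactants: 3 3-isopropoxycyclobut-3-ene-1,2-dione
Product: 4 4-hydroxy-3-isopropoxycyclobut-2-en-1-one
Conditions: LiAlH(OtBu)3 (1.05 equiv), THF, −78 °C; aq. potassium sodium tartrate, 0 °C
Reagents that add atoms: none
Why: Chemoselective 1,2-hydride reduction should occur at the ketone carbonyl next to the isopropoxy-bearing carbon, which is far more electrophilic than the vinylogous ester carbonyl (the site selectivity known for 1,2-additions to 3-alkoxycyclobutenediones), so the future quinone C1 is parked as a racemic carbinol that step 6 oxidises again.

**Step 3**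
Reactants: 4 4-hydroxy-3-isopropoxycyclobut-2-en-1-one; 5 octadecylmagnesium chloride
Product: 7 4-hydroxy-3-octadecylcyclobut-2-en-1-one, via 3-isopropoxy-1-octadecylcyclobut-2-ene-1,4-diol 6 (not isolated)
Conditions: 5 (2.2 equiv), THF, −78 to −20 °C; then 1 M HCl, THF, 0 °C
Reagents that add atoms: water, O
Why: The first equivalent of the Grignard reagent deprotonates the hydroxyl and the second adds 1,2 to the vinylogous ester carbonyl, after which acid ionises the tertiary allylic alcohol with help from the isopropoxy group and hydrolysis releases isopropanol (Stork–Danheiser alkylative carbonyl transposition), so the chain takes the place of the isopropoxy group next to the carbinol carbon; a competing addition–elimination at the isopropoxy-bearing carbon would give the same product, the tertiary centre of 6 is destroyed, the CH(OH) centre stays racemic, and scrambling of the ketol is blocked because its enediol would be a cyclobutadiene.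

**Step 4**
Reactants: 7 4-hydroxy-3-octadecylcyclobut-2-en-1-one; 8 2-chloro-1,1-dimethoxyethane
Product: 10 1-(methoxyethynyl)-3-octadecylcyclobut-2-ene-1,4-diol, via lithium methoxyacetylide 9 (not isolated)
Conditions: 8, LiNEt2 (3 equiv per 8, from Et2NH and n-BuLi), THF, 0 °C; then 7 added to 9 (2.5 equiv), −78 °C; H2O quench at −78 °C
Reagents that add atoms: none
Why: Threefold base-induced elimination from 8 gives the acetylide, whose first equivalent deprotonates the hydroxyl and whose second adds 1,2 to the strained, unhindered cyclobutenone carbonyl (acetylide addition to a ketone), the cold neutral quench sparing the ynol ether; the new tertiary carbinol forms as a mixture of diastereomers, which does not matter because the neighbouring carbinol is oxidised in step 6.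

**Step 5**
Reactants: 10 1-(methoxyethynyl)-3-octadecylcyclobut-2-ene-1,4-diol
Product: 11 1-[(Z)-2-methoxyethenyl]-3-octadecylcyclobut-2-ene-1,4-diol
Conditions: H2 (1 atm), Pd/CaCO3 poisoned with Pb(OAc)2 (Lindlar catalyst), quinoline, EtOAc, rt
Reagents that add atoms: none
Why: Syn delivery of hydrogen on the poisoned catalyst should stop at the (Z)-enol ether and leave the trisubstituted ring alkene and the allylic C–O bonds untouched (Lindlar semihydrogenation of an alkoxyethynyl carbinol, as in the Arens–van Dorp sequence); the double-bond geometry is set by this syn addition.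

**Step 6**
Reactants: 11 1-[(Z)-2-methoxyethenyl]-3-octadecylcyclobut-2-ene-1,4-diol
Product: 12 4-hydroxy-4-[(Z)-2-methoxyethenyl]-2-octadecylcyclobut-2-en-1-one
Conditions: activated MnO2 (excess), CH2Cl2, rt
Reagents that add atoms: none
Why: MnO2 should oxidise only the secondary allylic alcohol (allylic alcohol oxidation), since the tertiary carbinol cannot be oxidised and the neutral heterogeneous conditions spare the acid-labile 3-methoxyallylic alcohol; the CH(OH) centre is erased and both diastereomers converge on one racemic ketone.

**Step 7**
Reactants: 12 4-hydroxy-4-[(Z)-2-methoxyethenyl]-2-octadecylcyclobut-2-en-1-one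
Product: 16 2-methoxy-6-octadecylcyclohexa-2,5-diene-1,4-dione, via dienylketene 13 (not isolated), via cyclohexadienone 14 (not isolated), via hydroquinone 15 (not isolated)
Conditions: PhMe (dilute, degassed, base-washed glass), 110 °C; then Ag2O, rt
Reagents that add atoms: none
Why: Heating should open the four-membered ring of 12 by a conrotatory 4π electrocyclic reaction in which the hydroxyl rotates outward, so that the methoxyvinyl group lies cis to the ketene in 13; a thermally allowed disrotatory 6π electrocyclisation then joins the ketene carbon to the methoxy-bearing vinyl terminus to give dienone 14, tautomerisation gives hydroquinone 15, and Ag2O dehydrogenates it to 16. The closest known reaction type is the thermal ring expansion of 4-alkenyl-4-hydroxycyclobutenones to hydroquinones (Moore–Liebeskind rearrangement), here with a 2-alkoxyvinyl group as the alkenyl partner. The only ring formed is the carbocyclic six-membered ring, closed in a pericyclic 6π mode through the bond between the future carbonyl carbon C1 and C2, while the four-membered ring is consumed. The single sp3 centre of 14 forms as a racemate and disappears on aromatisation, so no stereocontrol is needed. The step needs torquoselectivity, secured by the outward preference of the donor hydroxyl; periselectivity for 6π closure over lactonisation or attack of the enol-ether β-carbon on the ketene, secured by the cis relation of ketene and vinyl group, the trans-placed enol hydroxyl and the aromatic driving force; and one substitution pattern, inherited from 12, in which the ketene carbon has the octadecyl-bearing carbon as neighbour so that only the 2,6-pattern can arise. One operation should thus deliver the ring, both ring oxygens on the right carbons, the methoxy group and the chain in their final places.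

**Compound list**
1 | diisopropyl squarate (3,4-diisopropoxycyclobut-3-ene-1,2-dione) | CC(C)OC1=C(OC(C)C)C(=O)C1=O | starting material
2 | 4-hydroxy-2,3-diisopropoxycyclobut-2-en-1-one (racemic) | CC(C)OC1=C(OC(C)C)C(O)C1=O | intermediate
3 | 3-isopropoxycyclobut-3-ene-1,2-dione | CC(C)OC1=CC(=O)C1=O | intermediate
4 | 4-hydroxy-3-isopropoxycyclobut-2-en-1-one (racemic) | CC(C)OC1=CC(=O)C1O | intermediate
5 | octadecylmagnesium chloride | CCCCCCCCCCCCCCCCCC[Mg]Cl | starting material
6 | 3-isopropoxy-1-octadecylcyclobut-2-ene-1,4-diol (diastereomer mixture) | CCCCCCCCCCCCCCCCCCC1(O)C=C(OC(C)C)C1O | intermediate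
7 | 4-hydroxy-3-octadecylcyclobut-2-en-1-one (racemic) | CCCCCCCCCCCCCCCCCCC1=CC(=O)C1O | intermediate
8 | 2-chloro-1,1-dimethoxyethane (chloroacetaldehyde dimethyl acetal) | COC(CCl)OC | starting material
9 | lithium methoxyacetylide | [Li]C#COC | intermediate
10 | 1-(methoxyethynyl)-3-octadecylcyclobut-2-ene-1,4-diol (cis and trans diols, each racemic) | CCCCCCCCCCCCCCCCCCC1=CC(O)(C#COC)C1O | intermediate
11 | 1-[(Z)-2-methoxyethenyl]-3-octadecylcyclobut-2-ene-1,4-diol (cis and trans diols, each racemic) | CCCCCCCCCCCCCCCCCCC1=CC(O)(/C=C\OC)C1O | intermediate
12 | 4-hydroxy-4-[(Z)-2-methoxyethenyl]-2-octadecylcyclobut-2-en-1-one (racemic) | CCCCCCCCCCCCCCCCCCC1=CC(O)(/C=C\OC)C1=O | intermediate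
13 | (3E,5Z)-4-hydroxy-6-methoxy-2-octadecylhexa-1,3,5-trien-1-one (dienylketene) | CCCCCCCCCCCCCCCCCCC(=C=O)/C=C(/O)\C=C/OC | intermediate
14 | 4-hydroxy-6-methoxy-2-octadecylcyclohexa-2,4-dien-1-one (racemic) | CCCCCCCCCCCCCCCCCCC1=CC(O)=CC(OC)C1=O | intermediate
15 | 2-methoxy-6-octadecylbenzene-1,4-diol | CCCCCCCCCCCCCCCCCCc1cc(O)cc(OC)c1O | intermediate
16 | 2-methoxy-6-octadecylcyclohexa-2,5-diene-1,4-dione | CCCCCCCCCCCCCCCCCCC1=CC(=O)C=C(OC)C1=O | target

**Step count and risks**

Total step count: 7. Longest linear sequence: 7 steps (from 1).

Steps most likely to fail: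

Step 7. The dienylketene may be diverted before it closes: oligomerisation through its enol hydroxyl, slow disrotatory closure because the (Z)-methoxy group must turn inward, or acid-triggered loss of the enol ether at 110 °C. The fallback gives up the ring expansion and builds the arene classically. It sets out from 5. Commercial 2-bromo-6-methoxyphenol F1 is protected with MOMCl and iPr2NEt as 1-bromo-3-methoxy-2-(methoxymethoxy)benzene F2. Kumada–Corriu coupling of F2 with 5 (PdCl2(dppf), THF, reflux) should give 1-methoxy-2-(methoxymethoxy)-3-octadecylbenzene F3, and HCl in MeOH should free 2-methoxy-6-octadecylphenol F4. Teuber oxidation of F4 with K2[ON(SO3)2] (aq. KH2PO4, CH2Cl2, Bu4NHSO4) should give the para-quinone, so the fallback comes back to the route at 16.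

Step 5. The hydrogenation may run on to the saturated ether, saturate the strained ring alkene, or stall through poisoning of the catalyst. The fallback replaces catalytic hydrogenation by hydride chemistry and sets out from 10. Alkoxide-directed trans-hydroalumination with LiAlH4 (THF, 0 °C, basic work-up) should give 1-[(E)-2-methoxyethenyl]-3-octadecylcyclobut-2-ene-1,4-diol F5. MnO2 should oxidise F5 to 4-hydroxy-4-[(E)-2-methoxyethenyl]-2-octadecylcyclobut-2-en-1-one F6. Heating F6 in toluene should open it to (3E,5E)-4-hydroxy-6-methoxy-2-octadecylhexa-1,3,5-trien-1-one F7, whose methoxy group points outward in the 6π closure. The fallback comes back to the route at 14.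

Step 4. The lithium alkoxide formed from the free hydroxyl of 7 may trigger oxyanion-accelerated opening of the strained ring or a ketol shift, or it may suppress carbonyl addition, so that the adduct is lost. The fallback uses a protecting group instead of the dianion and sets out from 7. Silylation (TBSCl, imidazole, DMF) should give 4-[(tert-butyldimethylsilyl)oxy]-3-octadecylcyclobut-2-en-1-one F8. Addition of 9 (1.2 equiv, THF, −78 °C) should give 4-[(tert-butyldimethylsilyl)oxy]-1-(methoxyethynyl)-3-octadecylcyclobut-2-en-1-ol F9. Bu4NF in THF should remove the silyl group under non-acidic conditions, and the fallback comes back to the route at 10.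

**Further compounds**
F1 | step 7 | 2-bromo-6-methoxyphenol | COc1cccc(Br)c1O
F2 | step 7 | 1-bromo-3-methoxy-2-(methoxymethoxy)benzene | COCOc1c(Br)cccc1OC
F3 | step 7 | 1-methoxy-2-(methoxymethoxy)-3-octadecylbenzene | CCCCCCCCCCCCCCCCCCc1cccc(OC)c1OCOC
F4 | step 7 | 2-methoxy-6-octadecylphenol | CCCCCCCCCCCCCCCCCCc1cccc(OC)c1O
F5 | step 5 | 1-[(E)-2-methoxyethenyl]-3-octadecylcyclobut-2-ene-1,4-diol | CCCCCCCCCCCCCCCCCCC1=CC(O)(/C=C/OC)C1O
F6 | step 5 | 4-hydroxy-4-[(E)-2-methoxyethenyl]-2-octadecylcyclobut-2-en-1-one | CCCCCCCCCCCCCCCCCCC1=CC(O)(/C=C/OC)C1=O
F7 | step 5 | (3E,5E)-4-hydroxy-6-methoxy-2-octadecylhexa-1,3,5-trien-1-one | CCCCCCCCCCCCCCCCCCC(=C=O)/C=C(/O)\C=C\OC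
F8 | step 4 | 4-[(tert-butyldimethylsilyl)oxy]-3-octadecylcyclobut-2-en-1-one | CCCCCCCCCCCCCCCCCCC1=CC(=O)C1O[Si](C)(C)C(C)(C)C
F9 | step 4 | 4-[(tert-butyldimethylsilyl)oxy]-1-(methoxyethynyl)-3-octadecylcyclobut-2-en-1-ol | CCCCCCCCCCCCCCCCCCC1=CC(O)(C#COC)C1O[Si](C)(C)C(C)(C)C
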